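**Plan**
- Cuts: ring C at O1–C2 and C2–C3, giving acetophenone 17 (ring A plus C4 and C3) and aroyl chloride 20 (ring B plus C2). Ring A is cut at C5–C6 with C5–C8 re-formed, giving cyclobutenone 10. Cutting C8–C7 and C4a–C4 then leads to diisopropyl squarate and two α-lithiated vinyl ethers.
- Enabling feature: ring A carries oxygen on C5, C7, C8 and C8a, carbon on C4a and hydrogen only on C6, and the C5 and C8 oxygens are para. A squarate core (C5, C4a, C8a, C8) joined to an α-alkoxyvinyl unit (C7, C6) delivers exactly this hydroquinone pattern.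
- Forward order: the four-membered ring is decorated (steps 1–2), ring A forms by ring opening and 6π closure (step 3), ring B arrives intact (steps 6–8), and ring C closes last (step 9).
- The C8 oxygen is methylated at the alkoxide stage, so the key step gives a hydroquinone monomethyl ether and not an oxidation-prone free hydroquinone.
- Stereochemistry: the target is achiral. The quaternary carbons of 4, 5, 9 and 10 are racemic and all end as sp2 carbons.

Key step: step 3

Remark: flavone numbering (O1, C2 to C8a) is used for all ring A precursors. Racemic compounds are drawn without configuration, and 22 is drawn as its diketo tautomer.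

**Step 1**
Reactants: 1 ethyl vinyl ether; 2 diisopropyl squarate (3,4-diisopropoxycyclobut-3-ene-1,2-dione)
Product: 6 3-(1-ethoxyvinyl)-4-isopropoxycyclobut-3-ene-1,2-dione, via 1-ethoxyvinyllithium 3 (not isolated), via lithium alkoxide adduct 4 (not isolated), via adduct trifluoroacetate 5 (not isolated)
Conditions: 1 (excess), t-BuLi, THF, −78 → 0 °C; add to 2, THF, −78 °C; (CF3CO)2O (1.1 equiv), −78 °C; pH 7 phosphate buffer, −78 °C → rt
Reagents that add atoms: water (O)
Why: α-Lithiation of the vinyl ether, 1,2-addition to one squarate carbonyl and trifluoroacetate-triggered allylic transposition with hydrolytic loss of one isopropoxy group is the standard conversion of a squarate ester into a 3-substituted 4-alkoxycyclobutenedione, the cold buffered quench should spare the enol ether (which is also deactivated by conjugation to the dione), and the racemic carbinol carbon of 4 and 5 becomes sp2 in 6.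

**Step 2**
Reactants: 6 3-(1-ethoxyvinyl)-4-isopropoxycyclobut-3-ene-1,2-dione; 7 tert-butyl vinyl ether
Product: 10 4-(1-tert-butoxyvinyl)-2-(1-ethoxyvinyl)-3-isopropoxy-4-methoxycyclobut-2-en-1-one (racemic), via 1-tert-butoxyvinyllithium 8 (not isolated), via lithium alkoxide 9 (not isolated)
Conditions: 7 (excess), t-BuLi, THF, −78 → 0 °C; 6, THF, −78 °C; MeOTf, −78 → 0 °C
Reagents that add atoms: methyl trifluoromethanesulfonate (COS(=O)(=O)C(F)(F)F)
Why: 1,2-Addition of organolithiums to 3-alkoxy-4-substituted cyclobutenediones takes place at the ketone-like carbonyl next to the alkoxy-bearing carbon, because the other carbonyl is a vinylogous ester; in situ O-methylation of the tertiary alkoxide with MeOTf is an established trap, and the new quaternary centre (future C8) forms as a racemate that needs no control since step 3 removes it.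

**Step 3**
Reactants: 10 4-(1-tert-butoxyvinyl)-2-(1-ethoxyvinyl)-3-isopropoxy-4-methoxycyclobut-2-en-1-one
Product: 13 5-tert-butoxy-2-(1-ethoxyvinyl)-3-isopropoxy-4-methoxyphenol, via dienylketene 11 (not isolated), via cyclohexadienone 12 (not isolated)
Conditions: toluene (degassed, dilute), 110 °C, Ar, base-washed glassware
Reagents that add atoms: none
Why: Heat cleaves the C5–C8 bond in a conrotatory 4π opening to dienylketene 11, whose ketene carbon C5 and vinyl terminus C6 join in a thermally allowed disrotatory 6π electrocyclization that closes the six-membered carbocycle (ring A) as dienone 12, and a proton shift from C6 to the C5 oxygen gives phenol 13. This is the Moore rearrangement of 4-alkenyl-4-alkoxycyclobutenones, established for squarate-derived substrates with many alkenyl groups, so the present pair of alkoxyvinyl substituents is a new member of a known class. The selectivity required is torquoselectivity: the C8 methoxy group, as the stronger π-donor, should rotate outward and so turn the tert-butoxyvinyl group inward, next to the ketene. Because C8 carries a methyl ether and no free hydroxyl, a ketene of the wrong geometry has no internal trap and can only reclose, so the equilibrium drains through the irreversible aromatization. The 1-ethoxyvinyl group on C4a is cross-conjugated in 11 and can at most enter a reversible 4π closure, so it should remain a spectator. No stereocentre is created, and the racemic quaternary carbon of 10 becomes the planar C8.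

**Step 4**
Reactants: 13 5-tert-butoxy-2-(1-ethoxyvinyl)-3-isopropoxy-4-methoxyphenol
Product: 15 1-(4-tert-butoxy-2-isopropoxy-3,6-dimethoxyphenyl)ethan-1-one, via aryl enol ether 14 (not isolated)
Conditions: MeI, K2CO3, DMF, rt; extractive work-up; then 0.5 M aq HCl, THF, 0 °C → rt
Reagents that add atoms: iodomethane (CI); water (O)
Why: Williamson methylation of the only free phenol (C5–OH) under basic conditions leaves both acid-labile groups intact, the following dilute-acid hydrolysis of the α-alkoxystyrene is much faster than cleavage of an aryl tert-butyl ether, and any enol ether hydrolysed early converges on the same ketone.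

**Step 5**
Reactants: 15 1-(4-tert-butoxy-2-isopropoxy-3,6-dimethoxyphenyl)ethan-1-one
Product: 17 1-(2,4-dihydroxy-3,6-dimethoxyphenyl)ethan-1-one, via bis(dichloroboryl) ether 16 (not isolated)
Conditions: BCl3 (3 equiv), CH2Cl2, −78 → 0 °C; then H2O
Reagents that add atoms: none
Why: Lewis acid dealkylation of aryl ethers with BCl3 is far faster for tertiary and secondary alkyl groups than for methyl, the C8a isopropyl ether is further activated by chelation to the acetyl oxygen, and the six-membered boron chelate so formed in 16 occupies that carbonyl, so the other ortho ether (C5–OMe) should not be activated.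

**Step 6**
Reactants: 18 3,5-dihydroxy-4-methoxybenzoic acid
Product: 19 tert-butyldimethylsilyl 3,5-bis(tert-butyldimethylsilyloxy)-4-methoxybenzoate
Conditions: TBSCl (3.5 equiv), imidazole, DMF, rt
Reagents that add atoms: tert-butyldimethylsilyl chloride (CC(C)(C)[Si](C)(C)Cl)
Why: Imidazole-promoted silylation covers both phenols and the carboxylic acid in one operation and provides the silyl ester needed for neutral activation in the next step.

**Step 7**
Reactants: 19 tert-butyldimethylsilyl 3,5-bis(tert-butyldimethylsilyloxy)-4-methoxybenzoate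
Product: 20 3,5-bis(tert-butyldimethylsilyloxy)-4-methoxybenzoyl chloride
Conditions: (COCl)2, DMF (cat.), CH2Cl2, 0 °C → rt; used crude
Reagents that add atoms: oxalyl chloride (O=C(Cl)C(=O)Cl)
Why: Silyl esters are converted directly into acid chlorides by the Vilsmeier-type chloroiminium salt, silicon leaves as the chlorosilane so no HCl is formed, and the phenolic silyl ethers should therefore persist.

**Step 8**
Reactants: 17 1-(2,4-dihydroxy-3,6-dimethoxyphenyl)ethan-1-one; 20 3,5-bis(tert-butyldimethylsilyloxy)-4-methoxybenzoyl chloride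
Product: 22 1-[3,5-bis(tert-butyldimethylsilyloxy)-4-methoxyphenyl]-3-(2,4-dihydroxy-3,6-dimethoxyphenyl)propane-1,3-dione, via trilithium trianion 21 (not isolated)
Conditions: 17, LiN(SiMe3)2 (4.5 equiv), THF, −78 → −10 °C; 20, −78 °C → rt; cold 1 M HCl
Reagents that add atoms: none
Why: This is the Claisen-type C-acylation of a hydroxyacetophenone lithium polyanion by an aroyl chloride, the direct variant of the Baker–Venkataraman route, in which the enolate carbon is the most nucleophilic site of 21, any 2-O-aroyl ester would be carried to the same diketone by acyl transfer under the excess base, and the extra equivalent of base stores the acidic product as its enolate.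

**Step 9**
Reactants: 22 1-[3,5-bis(tert-butyldimethylsilyloxy)-4-methoxyphenyl]-3-(2,4-dihydroxy-3,6-dimethoxyphenyl)propane-1,3-dione
Product: 24 7-hydroxy-2-(3,5-dihydroxy-4-methoxyphenyl)-5,8-dimethoxy-4H-chromen-4-one (CNP0218554.0), via bis-silylated flavone 23 (not isolated)
Conditions: AcOH, H2SO4 (0.5% v/v), 95–100 °C
Reagents that add atoms: none
Why: Acid-catalysed cyclodehydration of an o-hydroxyaryl 1,3-diketone (6-exo-trig addition of the C8a hydroxyl to the aroyl carbonyl, then loss of water) closes ring C in only one sense because the other ortho position is a methyl ether, and the hot acidic acetic acid also solvolyses the two phenolic silyl ethers while aryl methyl ethers are inert to it.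

**Compound list**
1 | ethyl vinyl ether | C=COCC | starting material
2 | diisopropyl squarate | CC(C)OC1=C(OC(C)C)C(=O)C1=O | starting material
3 | 1-ethoxyvinyllithium | [Li]C(=C)OCC | intermediate
4 | lithium 1-(1-ethoxyvinyl)-2,3-diisopropoxy-4-oxocyclobut-2-en-1-olate (racemic) | [Li+].[O-]C1(C(=C)OCC)C(OC(C)C)=C(OC(C)C)C1=O | intermediate
5 | 1-(1-ethoxyvinyl)-2,3-diisopropoxy-4-oxocyclobut-2-en-1-yl trifluoroacetate (racemic) | CCOC(=C)C1(OC(=O)C(F)(F)F)C(OC(C)C)=C(OC(C)C)C1=O | intermediate
6 | 3-(1-ethoxyvinyl)-4-isopropoxycyclobut-3-ene-1,2-dione | CCOC(=C)C1=C(OC(C)C)C(=O)C1=O | intermediate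
7 | tert-butyl vinyl ether | C=COC(C)(C)C | starting material
8 | 1-tert-butoxyvinyllithium | [Li]C(=C)OC(C)(C)C | intermediate
9 | lithium 1-(1-tert-butoxyvinyl)-3-(1-ethoxyvinyl)-2-isopropoxy-4-oxocyclobut-2-en-1-olate (racemic) | [Li+].[O-]C1(C(=C)OC(C)(C)C)C(OC(C)C)=C(C(=C)OCC)C1=O | intermediate
10 | 4-(1-tert-butoxyvinyl)-2-(1-ethoxyvinyl)-3-isopropoxy-4-methoxycyclobut-2-en-1-one (racemic) | CCOC(=C)C1=C(OC(C)C)C(OC)(C(=C)OC(C)(C)C)C1=O | intermediate
11 | (3Z)-5-tert-butoxy-2-(1-ethoxyvinyl)-3-isopropoxy-4-methoxyhexa-1,3,5-trien-1-one | CCOC(=C)C(=C=O)/C(OC(C)C)=C(\C(=C)OC(C)(C)C)OC | intermediate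
12 | 5-tert-butoxy-2-(1-ethoxyvinyl)-3-isopropoxy-4-methoxycyclohexa-2,4-dien-1-one | CCOC(=C)C1=C(OC(C)C)C(OC)=C(OC(C)(C)C)CC1=O | intermediate
13 | 5-tert-butoxy-2-(1-ethoxyvinyl)-3-isopropoxy-4-methoxyphenol | CCOC(=C)c1c(O)cc(OC(C)(C)C)c(OC)c1OC(C)C | intermediate
14 | 1-tert-butoxy-4-(1-ethoxyvinyl)-3-isopropoxy-2,5-dimethoxybenzene | CCOC(=C)c1c(OC)cc(OC(C)(C)C)c(OC)c1OC(C)C | intermediate
15 | 1-(4-tert-butoxy-2-isopropoxy-3,6-dimethoxyphenyl)ethan-1-one | CC(=O)c1c(OC)cc(OC(C)(C)C)c(OC)c1OC(C)C | intermediate
16 | 1-[2,4-bis(dichloroboryloxy)-3,6-dimethoxyphenyl]ethan-1-one | CC(=O)c1c(OC)cc(OB(Cl)Cl)c(OC)c1OB(Cl)Cl | intermediate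
17 | 1-(2,4-dihydroxy-3,6-dimethoxyphenyl)ethan-1-one | CC(=O)c1c(OC)cc(O)c(OC)c1O | intermediate
18 | 3,5-dihydroxy-4-methoxybenzoic acid | COc1c(O)cc(C(=O)O)cc1O | starting material
19 | tert-butyldimethylsilyl 3,5-bis(tert-butyldimethylsilyloxy)-4-methoxybenzoate | COc1c(O[Si](C)(C)C(C)(C)C)cc(C(=O)O[Si](C)(C)C(C)(C)C)cc1O[Si](C)(C)C(C)(C)C | intermediate
20 | 3,5-bis(tert-butyldimethylsilyloxy)-4-methoxybenzoyl chloride | COc1c(O[Si](C)(C)C(C)(C)C)cc(C(=O)Cl)cc1O[Si](C)(C)C(C)(C)C | intermediate
21 | trilithium enolate bis(phenolate) of 17 | [Li+].[Li+].[Li+].C=C([O-])c1c(OC)cc([O-])c(OC)c1[O-] | intermediate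
22 | 1-[3,5-bis(tert-butyldimethylsilyloxy)-4-methoxyphenyl]-3-(2,4-dihydroxy-3,6-dimethoxyphenyl)propane-1,3-dione | COc1cc(O)c(OC)c(O)c1C(=O)CC(=O)c1cc(O[Si](C)(C)C(C)(C)C)c(OC)c(O[Si](C)(C)C(C)(C)C)c1 | intermediate
23 | 2-[3,5-bis(tert-butyldimethylsilyloxy)-4-methoxyphenyl]-7-hydroxy-5,8-dimethoxy-4H-chromen-4-one | COc1c(O[Si](C)(C)C(C)(C)C)cc(-c2cc(=O)c3c(OC)cc(O)c(OC)c3o2)cc1O[Si](C)(C)C(C)(C)C | intermediate
24 | 7-hydroxy-2-(3,5-dihydroxy-4-methoxyphenyl)-5,8-dimethoxy-4H-chromen-4-one | COc1c(O)cc(-c2cc(=O)c3c(OC)cc(O)c(OC)c3o2)cc1O | target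

**Step count**
Total steps: 9. Longest linear sequence: 7 (steps 1, 2, 3, 4, 5, 8, 9).

**Steps most likely to fail**

**Step 2.**
- What may go wrong: α-deprotonation of the hindered vinyl ether may be incomplete, so that residual t-BuLi attacks 6. The crowded tertiary alkoxide may also be methylated sluggishly.
- Fallback, from 6 back to 17: the tert-butyl group is replaced by a second isopropyl group, so that C7 and C8a carry the same ether and are freed together. Commercial isopropyl vinyl ether is lithiated in the same way as 1 to give 1-isopropoxyvinyllithium F1. Adding this to 6 and trapping with MeOTf should give 2-(1-ethoxyvinyl)-3-isopropoxy-4-(1-isopropoxyvinyl)-4-methoxycyclobut-2-en-1-one F2. Thermolysis in toluene should give 2-(1-ethoxyvinyl)-3,5-diisopropoxy-4-methoxyphenol F3. Methylation with MeI and K2CO3 gives 4-(1-ethoxyvinyl)-1,3-diisopropoxy-2,5-dimethoxybenzene F4, and dilute acid gives 1-(2,4-diisopropoxy-3,6-dimethoxyphenyl)ethan-1-one F5. BCl3 then removes both secondary ethers, the chelated one first, and the boron chelate shields C5–OMe while the C7 ether is cleaved, which leads to 17.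

**Step 1.**
- What may go wrong: the enol ether may be protonated and hydrolysed, or C-trifluoroacetylated, while the trifluoroacetate ionises and the dione is released.
- Fallback, from 2 back to 15: the acetyl group is masked as an acid-tolerant isopropenyl group and unveiled by alkene cleavage. Isopropenylmagnesium bromide adds to 2 to give 4-hydroxy-2,3-diisopropoxy-4-(prop-1-en-2-yl)cyclobut-2-en-1-one F6. Catalytic concentrated HCl in CH2Cl2 converts this into 3-isopropoxy-4-(prop-1-en-2-yl)cyclobut-3-ene-1,2-dione F7. Addition of 8 and MeOTf trapping give 4-(1-tert-butoxyvinyl)-3-isopropoxy-4-methoxy-2-(prop-1-en-2-yl)cyclobut-2-en-1-one F8. Thermolysis gives 5-tert-butoxy-3-isopropoxy-4-methoxy-2-(prop-1-en-2-yl)phenol F9, and methylation gives 1-tert-butoxy-3-isopropoxy-2,5-dimethoxy-4-(prop-1-en-2-yl)benzene F10. Lemieux–Johnson oxidation (OsO4 cat., NaIO4, 2,6-lutidine, dioxane–H2O) cleaves the alkene to 15.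

**Step 3.**
- What may go wrong: proton transfer from the nascent phenol to the neighbouring enol ether, thermal loss of isobutene from the tert-butyl enol ether, and ketene oligomerisation may all compete with ring closure, and the electron-rich phenol may degrade on isolation.
- Fallback, from 6 back to 14: ring A is taken out at the quinone oxidation level, where no acidic hydroxyl sits beside the enol ether. Alkoxide 9 is quenched with aqueous NH4Cl instead of MeOTf to give 4-(1-tert-butoxyvinyl)-2-(1-ethoxyvinyl)-4-hydroxy-3-isopropoxycyclobut-2-en-1-one F11. Thermolysis gives 5-tert-butoxy-2-(1-ethoxyvinyl)-3-isopropoxybenzene-1,4-diol F12, which is oxidised in the same flask with Ag2O and K2CO3 to 5-tert-butoxy-2-(1-ethoxyvinyl)-3-isopropoxycyclohexa-2,5-diene-1,4-dione F13. The neutral quinone is purified. It is then reduced with Na2S2O4 and methylated at once on both oxygens with Me2SO4 and K2CO3 in acetone to give 14, which is hydrolysed as in step 4.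

**Further compounds**
F1 | step 2 | 1-isopropoxyvinyllithium | [Li]C(=C)OC(C)C
F2 | step 2 | 2-(1-ethoxyvinyl)-3-isopropoxy-4-(1-isopropoxyvinyl)-4-methoxycyclobut-2-en-1-one (racemic) | CCOC(=C)C1=C(OC(C)C)C(OC)(C(=C)OC(C)C)C1=O
F3 | step 2 | 2-(1-ethoxyvinyl)-3,5-diisopropoxy-4-methoxyphenol | CCOC(=C)c1c(O)cc(OC(C)C)c(OC)c1OC(C)C
F4 | step 2 | 4-(1-ethoxyvinyl)-1,3-diisopropoxy-2,5-dimethoxybenzene | CCOC(=C)c1c(OC)cc(OC(C)C)c(OC)c1OC(C)C
F5 | step 2 | 1-(2,4-diisopropoxy-3,6-dimethoxyphenyl)ethan-1-one | CC(=O)c1c(OC)cc(OC(C)C)c(OC)c1OC(C)C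
F6 | step 1 | 4-hydroxy-2,3-diisopropoxy-4-(prop-1-en-2-yl)cyclobut-2-en-1-one (racemic) | CC(=C)C1(O)C(OC(C)C)=C(OC(C)C)C1=O
F7 | step 1 | 3-isopropoxy-4-(prop-1-en-2-yl)cyclobut-3-ene-1,2-dione | CC(=C)C1=C(OC(C)C)C(=O)C1=O
F8 | step 1 | 4-(1-tert-butoxyvinyl)-3-isopropoxy-4-methoxy-2-(prop-1-en-2-yl)cyclobut-2-en-1-one (racemic) | CC(=C)C1=C(OC(C)C)C(OC)(C(=C)OC(C)(C)C)C1=O
F9 | step 1 | 5-tert-butoxy-3-isopropoxy-4-methoxy-2-(prop-1-en-2-yl)phenol | CC(=C)c1c(O)cc(OC(C)(C)C)c(OC)c1OC(C)C
F10 | step 1 | 1-tert-butoxy-3-isopropoxy-2,5-dimethoxy-4-(prop-1-en-2-yl)benzene | CC(=C)c1c(OC)cc(OC(C)(C)C)c(OC)c1OC(C)C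
F11 | step 3 | 4-(1-tert-butoxyvinyl)-2-(1-ethoxyvinyl)-4-hydroxy-3-isopropoxycyclobut-2-en-1-one (racemic) | CCOC(=C)C1=C(OC(C)C)C(O)(C(=C)OC(C)(C)C)C1=O
F12 | step 3 | 5-tert-butoxy-2-(1-ethoxyvinyl)-3-isopropoxybenzene-1,4-diol | CCOC(=C)c1c(O)cc(OC(C)(C)C)c(O)c1OC(C)C
F13 | step 3 | 5-tert-butoxy-2-(1-ethoxyvinyl)-3-isopropoxycyclohexa-2,5-diene-1,4-dione | CCOC(=C)C1=C(OC(C)C)C(=O)C(OC(C)(C)C)=CC1=O
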